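**Retrosynthetic overview**

- The route rests on C2 of ring B (the dihydrofuran ring): it is a single sp3 carbon bonded only to O1, C3, H and the guaiacyl ring. Ring B is therefore cut at O1–C2 and C2–C3, and C2 is delivered as a benzylic sulfonium ylide carbon to the O1–C7a–C3a–C3 heterodiene of an ortho-quinone methide of ring A (the benzo ring), a (4+1) annulation.
- The ortho-quinone methide is released from a racemic 2-(1-tosylalkyl)phenol, made from 5-bromo-ortho-vanillin by hydroxymethylation, primary silylation and sulfinate substitution. The ylide comes from the (2R,5R)-2,5-dimethylthiolanium salt of O-TIPS-vanillyl bromide.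
- Ring B is the only ring formed (step 10), together with both stereocentres. The stilbene arm is then attached at C5 by Heck coupling with 3,5-bis(silyloxy)styrene, and one fluoride step removes all silyl groups.

Key step: step 10

Assumption (remark on the chemistry): the (2R,5R)-thiolanium ylide is taken to present the same face of its benzylic carbon to the ortho-quinone methide as it does to aldehydes, and that face corresponds to 2R here. Should a test run show the opposite sense, (2R,5R)-hexane-2,5-diol is used in steps 7 and 8 and nothing else changes.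

**Route**

Step 1
Reactants: 1 5-bromo-2-hydroxy-3-methoxybenzaldehyde
Product: 3 1-(5-bromo-2-hydroxy-3-methoxyphenyl)ethane-1,2-diol (racemic), via silyl carbinol 2 (not isolated)
Conditions: (i-PrO)Me2SiCH2MgCl (2.5 equiv, from ClCH2SiMe2(Oi-Pr) and Mg), THF, 0 °C; aq. NH4Cl; crude 2, then 30% H2O2, KF, KHCO3, MeOH/THF, rt
Reagents that add atoms: (isopropoxydimethylsilyl)methylmagnesium chloride, CC(C)O[Si](C)(C)C[Mg]Cl; hydrogen peroxide, OO
Why: Nucleophilic hydroxymethylation, in which one equivalent of the silylmethyl Grignard reagent deprotonates the phenol, the next adds to the aldehyde, and Tamao–Fleming oxidation of the C–Si bond of 2 under buffered fluoride conditions (which avoid Peterson elimination) should give the diol; the carbinol centre is racemic and is erased later in the ortho-quinone methide.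

Step 2
Reactants: 3 1-(5-bromo-2-hydroxy-3-methoxyphenyl)ethane-1,2-diol
Product: 4 4-bromo-2-[2-(tert-butyldiphenylsilyloxy)-1-hydroxyethyl]-6-methoxyphenol (racemic)
Conditions: TBDPSCl (1.05 equiv), imidazole, CH2Cl2, 0 °C
Reagents that add atoms: tert-butyl(chloro)diphenylsilane, CC(C)(C)[Si](Cl)(c1ccccc1)c1ccccc1
Why: Kinetically controlled silyl ether formation with the bulky chlorosilane should select the primary hydroxyl over the secondary benzylic hydroxyl and the hindered, hydrogen-bonded 2,6-disubstituted phenol.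

Step 3
Reactants: 4 4-bromo-2-[2-(tert-butyldiphenylsilyloxy)-1-hydroxyethyl]-6-methoxyphenol
Product: 5 4-bromo-2-[2-(tert-butyldiphenylsilyloxy)-1-(4-methylbenzenesulfonyl)ethyl]-6-methoxyphenol (racemic)
Conditions: p-TolSO2H (2 equiv), MgSO4, CH2Cl2, rt → 35 °C
Reagents that add atoms: 4-methylbenzenesulfinic acid, Cc1ccc(S(=O)O)cc1
Why: Acid-promoted ionisation of the ortho-hydroxybenzylic alcohol and S-alkylation of the sulfinate (SN1-type substitution, the usual entry to 2-(1-tosylalkyl)phenols) should give the sulfone, with the acid-stable TBDPS ether surviving the sulfinic acid; the centre is racemic by design.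

Step 4
Reactants: 6 vanillin (4-hydroxy-3-methoxybenzaldehyde)
Product: 7 3-methoxy-4-(triisopropylsilyloxy)benzaldehyde
Conditions: TIPSCl, imidazole, DMF, rt
Reagents that add atoms: chlorotriisopropylsilane, CC(C)[Si](Cl)(C(C)C)C(C)C
Why: Standard phenol silylation, the bulky TIPS ether being chosen to survive hydride, Appel, carbonate and Heck conditions.

Step 5
Reactants: 7 3-methoxy-4-(triisopropylsilyloxy)benzaldehyde
Product: 8 [3-methoxy-4-(triisopropylsilyloxy)phenyl]methanol
Conditions: NaBH4, MeOH/THF, 0 °C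
Reagents that add atoms: none
Why: Chemoselective hydride reduction of the aldehyde at 0 °C leaves the aryl silyl ether intact.

Step 6
Reactants: 8 [3-methoxy-4-(triisopropylsilyloxy)phenyl]methanol
Product: 9 4-(bromomethyl)-2-methoxy-1-(triisopropylsilyloxy)benzene
Conditions: CBr4, PPh3, CH2Cl2, 0 °C; used crude
Reagents that add atoms: carbon tetrabromide, BrC(Br)(Br)Br
Why: Appel bromination converts the electron-rich benzylic alcohol into the bromide under neutral conditions that do not threaten the silyl ether.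

Step 7
Reactants: 10 (2S,5S)-hexane-2,5-diol
Product: 11 (2S,5S)-hexane-2,5-diyl dimethanesulfonate
Conditions: MsCl, Et3N, CH2Cl2, –20 → 0 °C
Reagents that add atoms: methanesulfonyl chloride, CS(=O)(=O)Cl
Why: Mesylation takes place at oxygen, so both stereocentres are retained.

Step 8
Reactants: 11 (2S,5S)-hexane-2,5-diyl dimethanesulfonate
Product: 12 (2R,5R)-2,5-dimethylthiolane
Conditions: Na2S·9H2O, DMSO, rt; pentane extraction, distillation
Reagents that add atoms: sodium sulfide, [Na+].[Na+].[S-2]
Why: Two SN2 displacements by sulfur, the first intermolecular and the second 5-exo-tet, invert both centres and should give the C2-symmetric (2R,5R)-thiolane.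

Step 9
Reactants: 9 4-(bromomethyl)-2-methoxy-1-(triisopropylsilyloxy)benzene; 12 (2R,5R)-2,5-dimethylthiolane
Product: 13 (2R,5R)-1-[3-methoxy-4-(triisopropylsilyloxy)benzyl]-2,5-dimethylthiolan-1-ium tetrafluoroborate
Conditions: AgBF4, CH2Cl2, 0 °C → rt, dark; filtration, precipitation with Et2O
Reagents that add atoms: silver tetrafluoroborate, [Ag+].F[B-](F)(F)F
Why: S-Alkylation of the sulfide by the benzylic bromide is driven by precipitation of AgBr and gives the salt of a non-nucleophilic anion; because the thiolane is C2-symmetric, sulfur is not a stereocentre and a single salt should form.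

Step 10
Reactants: 5 4-bromo-2-[2-(tert-butyldiphenylsilyloxy)-1-(4-methylbenzenesulfonyl)ethyl]-6-methoxyphenol; 13 (2R,5R)-1-[3-methoxy-4-(triisopropylsilyloxy)benzyl]-2,5-dimethylthiolan-1-ium tetrafluoroborate
Product: 17 (2R,3S)-5-bromo-3-[(tert-butyldiphenylsilyloxy)methyl]-7-methoxy-2-[3-methoxy-4-(triisopropylsilyloxy)phenyl]-2,3-dihydro-1-benzofuran (trans), via ortho-quinone methide 14 (not isolated), via thiolanium ylide 15 (not isolated), via anti betaine 16 (not isolated)
Conditions: 13 (1.5 equiv), Cs2CO3 (3 equiv), MeCN/CH2Cl2 (1:1), –20 °C → rt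
Reagents that add atoms: none
Why: Proposed new method: Cs2CO3 deprotonates the phenol of 5, 1,4-elimination of toluenesulfinate gives the planar ortho-quinone methide 14 (so the racemic sulfone converges), and the same base forms the semi-stabilised benzylic ylide 15, whose carbon adds to the methide carbon (C2–C3) with rearomatisation of ring A to give betaine 16. The phenoxide then displaces the thiolane at C2 with inversion (O1–C2), a 5-exo-tet closure that forms ring B. The closest known reactions are the base-mediated (4+1) annulation of ortho-quinone methides from 2-(1-tosylalkyl)phenols with carbonyl-stabilised sulfonium ylides, which gives trans-2,3-dihydrobenzofurans, and the asymmetric benzylidene transfer from C2-symmetric thiolanium ylides to aldehydes; a chiral benzylic ylide has not been used on this heterodiene. C2 is controlled by the thiolane: the ylide reacts with its aryl group turned away from the ring and one face blocked by the flanking methyl group, and the face that leads to (S,S)-stilbene oxides with the (2R,5R)-thiolane corresponds to 2R here, because C3 ranks below the aryl group whereas an oxirane carbon ranks above it. C3 follows from C2, since the approach that keeps the guaiacyl ring and the silyloxymethyl group apart leads to the anti betaine and hence to the trans ring. The step needs capture of 14 by the ylide to outrun the 1,5-hydrogen shift of 14 and benzylation of the phenoxide or the sulfinate by 13, which the slow release of 14 into an excess of the soft ylide and the hindered 2,6-disubstituted phenoxide should secure.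

Step 11
Reactants: 18 3,5-dihydroxybenzaldehyde
Product: 19 3,5-bis(tert-butyldimethylsilyloxy)benzaldehyde
Conditions: TBSCl (2.4 equiv), imidazole, DMF, rt
Reagents that add atoms: tert-butyl(chloro)dimethylsilane, CC(C)(C)[Si](C)(C)Cl
Why: Standard double silylation of the two phenols.

Step 12
Reactants: 19 3,5-bis(tert-butyldimethylsilyloxy)benzaldehyde
Product: 20 3,5-bis(tert-butyldimethylsilyloxy)styrene
Conditions: Ph3PCH3Br, KN(SiMe3)2, THF, 0 °C; then 19, 0 °C → rt
Reagents that add atoms: methyltriphenylphosphonium bromide, C[P+](c1ccccc1)(c1ccccc1)c1ccccc1.[Br-]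
Why: Wittig methylenation with the preformed non-stabilised ylide converts the aldehyde into the terminal alkene without touching the aryl silyl ethers.

Step 13
Reactants: 17 (2R,3S)-5-bromo-3-[(tert-butyldiphenylsilyloxy)methyl]-7-methoxy-2-[3-methoxy-4-(triisopropylsilyloxy)phenyl]-2,3-dihydro-1-benzofuran; 20 3,5-bis(tert-butyldimethylsilyloxy)styrene
Product: 21 (2R,3S)-5-{(E)-2-[3,5-bis(tert-butyldimethylsilyloxy)phenyl]ethenyl}-3-[(tert-butyldiphenylsilyloxy)methyl]-7-methoxy-2-[3-methoxy-4-(triisopropylsilyloxy)phenyl]-2,3-dihydro-1-benzofuran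
Conditions: Pd(OAc)2 (5 mol%), P(o-tol)3, Et3N, DMF, 100 °C
Reagents that add atoms: none
Why: Mizoroki–Heck reaction, in which oxidative addition of zerovalent palladium into the C5–Br bond, syn insertion of the styrene at its terminal carbon and syn β-hydride elimination should give the E-stilbene, while the TIPS ether keeps the guaiacyl phenol masked so that ring B cannot open through a para-quinone methide and C2 and C3 stay untouched.

Step 14
Reactants: 21 (2R,3S)-5-{(E)-2-[3,5-bis(tert-butyldimethylsilyloxy)phenyl]ethenyl}-3-[(tert-butyldiphenylsilyloxy)methyl]-7-methoxy-2-[3-methoxy-4-(triisopropylsilyloxy)phenyl]-2,3-dihydro-1-benzofuran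
Product: 22 gnetofuran A
Conditions: TBAF, AcOH (1:1, excess), THF, 0 °C → rt, argon
Reagents that add atoms: none
Why: Fluoride cleaves the three aryl silyl ethers and the primary TBDPS ether, and the acetic acid buffer keeps the phenols protonated so that neither base-induced opening of ring B at C2 nor oxidation of the stilbene polyphenol should intervene; no stereocentre is involved.

**Compound list**

1 | 5-bromo-2-hydroxy-3-methoxybenzaldehyde | COc1cc(Br)cc(C=O)c1O | starting material
2 | 4-bromo-2-[1-hydroxy-2-(isopropoxydimethylsilyl)ethyl]-6-methoxyphenol (racemic) | COc1cc(Br)cc(C(O)C[Si](C)(C)OC(C)C)c1O | intermediate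
3 | 1-(5-bromo-2-hydroxy-3-methoxyphenyl)ethane-1,2-diol (racemic) | COc1cc(Br)cc(C(O)CO)c1O | intermediate
4 | 4-bromo-2-[2-(tert-butyldiphenylsilyloxy)-1-hydroxyethyl]-6-methoxyphenol (racemic) | COc1cc(Br)cc(C(O)CO[Si](c2ccccc2)(c2ccccc2)C(C)(C)C)c1O | intermediate
5 | 4-bromo-2-[2-(tert-butyldiphenylsilyloxy)-1-(4-methylbenzenesulfonyl)ethyl]-6-methoxyphenol (racemic) | COc1cc(Br)cc(C(CO[Si](c2ccccc2)(c2ccccc2)C(C)(C)C)S(=O)(=O)c2ccc(C)cc2)c1O | intermediate
6 | vanillin | COc1cc(C=O)ccc1O | starting material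
7 | 3-methoxy-4-(triisopropylsilyloxy)benzaldehyde | COc1cc(C=O)ccc1O[Si](C(C)C)(C(C)C)C(C)C | intermediate
8 | [3-methoxy-4-(triisopropylsilyloxy)phenyl]methanol | COc1cc(CO)ccc1O[Si](C(C)C)(C(C)C)C(C)C | intermediate
9 | 4-(bromomethyl)-2-methoxy-1-(triisopropylsilyloxy)benzene | COc1cc(CBr)ccc1O[Si](C(C)C)(C(C)C)C(C)C | intermediate
10 | (2S,5S)-hexane-2,5-diol | C[C@H](O)CC[C@H](C)O | starting material
11 | (2S,5S)-hexane-2,5-diyl dimethanesulfonate | C[C@H](OS(C)(=O)=O)CC[C@H](C)OS(C)(=O)=O | intermediate
12 | (2R,5R)-2,5-dimethylthiolane | C[C@@H]1CC[C@@H](C)S1 | intermediate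
13 | (2R,5R)-1-[3-methoxy-4-(triisopropylsilyloxy)benzyl]-2,5-dimethylthiolan-1-ium tetrafluoroborate | C[C@@H]1CC[C@@H](C)[S+]1Cc1ccc(O[Si](C(C)C)(C(C)C)C(C)C)c(OC)c1.F[B-](F)(F)F | intermediate
14 | (E)-4-bromo-6-[2-(tert-butyldiphenylsilyloxy)ethylidene]-2-methoxycyclohexa-2,4-dien-1-one (ortho-quinone methide) | COC1=CC(Br)=C/C(=C\CO[Si](c2ccccc2)(c2ccccc2)C(C)(C)C)C1=O | intermediate
15 | [(2R,5R)-2,5-dimethylthiolan-1-ium-1-yl][3-methoxy-4-(triisopropylsilyloxy)phenyl]methanide (ylide) | C[C@@H]1CC[C@@H](C)[S+]1[CH-]c1ccc(O[Si](C(C)C)(C(C)C)C(C)C)c(OC)c1 | intermediate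
16 | anti betaine: 4-bromo-2-{3-(tert-butyldiphenylsilyloxy)-1-[(2R,5R)-2,5-dimethylthiolan-1-ium-1-yl]-1-[3-methoxy-4-(triisopropylsilyloxy)phenyl]propan-2-yl}-6-methoxyphenolate | COc1cc([C@H]([C@H](CO[Si](c2ccccc2)(c2ccccc2)C(C)(C)C)c2cc(Br)cc(OC)c2[O-])[S+]2[C@H](C)CC[C@H]2C)ccc1O[Si](C(C)C)(C(C)C)C(C)C | intermediate
17 | (2R,3S)-5-bromo-3-[(tert-butyldiphenylsilyloxy)methyl]-7-methoxy-2-[3-methoxy-4-(triisopropylsilyloxy)phenyl]-2,3-dihydro-1-benzofuran | COc1cc([C@@H]2Oc3c(OC)cc(Br)cc3[C@H]2CO[Si](c2ccccc2)(c2ccccc2)C(C)(C)C)ccc1O[Si](C(C)C)(C(C)C)C(C)C | intermediate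
18 | 3,5-dihydroxybenzaldehyde | O=Cc1cc(O)cc(O)c1 | starting material
19 | 3,5-bis(tert-butyldimethylsilyloxy)benzaldehyde | O=Cc1cc(O[Si](C)(C)C(C)(C)C)cc(O[Si](C)(C)C(C)(C)C)c1 | intermediate
20 | 3,5-bis(tert-butyldimethylsilyloxy)styrene | C=Cc1cc(O[Si](C)(C)C(C)(C)C)cc(O[Si](C)(C)C(C)(C)C)c1 | intermediate
21 | (2R,3S)-5-{(E)-2-[3,5-bis(tert-butyldimethylsilyloxy)phenyl]ethenyl}-3-[(tert-butyldiphenylsilyloxy)methyl]-7-methoxy-2-[3-methoxy-4-(triisopropylsilyloxy)phenyl]-2,3-dihydro-1-benzofuran | COc1cc([C@@H]2Oc3c(OC)cc(/C=C/c4cc(O[Si](C)(C)C(C)(C)C)cc(O[Si](C)(C)C(C)(C)C)c4)cc3[C@H]2CO[Si](c2ccccc2)(c2ccccc2)C(C)(C)C)ccc1O[Si](C(C)C)(C(C)C)C(C)C | intermediate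
22 | gnetofuran A, 5-{(E)-2-[(2R,3S)-2-(4-hydroxy-3-methoxyphenyl)-3-(hydroxymethyl)-7-methoxy-2,3-dihydro-1-benzofuran-5-yl]ethenyl}benzene-1,3-diol | COc1cc([C@@H]2Oc3c(OC)cc(/C=C/c4cc(O)cc(O)c4)cc3[C@H]2CO)ccc1O | target

**Step count**

Total: 14 steps. Longest linear sequence: 7 steps (6 → 7 → 8 → 9 → 13 → 17 → 21 → 22; steps 4, 5, 6, 9, 10, 13, 14).

**Steps most likely to fail, with fallbacks**

1. Step 10 (proposed new method). The thiolane may discriminate the two faces of the ylide carbon poorly, the syn approach may compete and erode the trans selectivity, or the ortho-quinone methide may be lost by 1,5-hydrogen shift or the sulfonium salt by benzyl transfer to phenoxide or sulfinate before annulation. The fallback uses known chemistry, sets out from bromide 9 and returns at 17. Commercial 4-bromo-2-methoxyphenol (COc1cc(Br)ccc1O) is iodinated ortho to the hydroxyl (NIS, TsOH cat., MeCN) to 4-bromo-2-iodo-6-methoxyphenol F1. Williamson etherification with 9 (K2CO3, DMF, rt) gives 5-bromo-1-iodo-3-methoxy-2-{[3-methoxy-4-(triisopropylsilyloxy)phenyl]methoxy}benzene F2. Palladium-catalysed coupling of the C–I bond with methyl diazoacetate (Pd(PPh3)4, Ag2CO3, Et3N, toluene, rt) should give methyl 2-(5-bromo-3-methoxy-2-{[3-methoxy-4-(triisopropylsilyloxy)phenyl]methoxy}phenyl)-2-diazoacetate F3. Enantioselective intramolecular C–H insertion of the rhodium carbene into the benzylic ether C–H bond (Rh2(S-PTTL)4 or its antipode, whichever delivers 2R; toluene, –60 °C) should give methyl cis-(2R,3S)-5-bromo-7-methoxy-2-[3-methoxy-4-(triisopropylsilyloxy)phenyl]-2,3-dihydro-1-benzofuran-3-carboxylate F4. NaOMe in MeOH epimerises C3 to methyl trans-(2R,3R)-5-bromo-7-methoxy-2-[3-methoxy-4-(triisopropylsilyloxy)phenyl]-2,3-dihydro-1-benzofuran-3-carboxylate F5. i-Bu2AlH (CH2Cl2, –78 → 0 °C) reduces the ester to [(2R,3S)-5-bromo-7-methoxy-2-[3-methoxy-4-(triisopropylsilyloxy)phenyl]-2,3-dihydro-1-benzofuran-3-yl]methanol F6, and TBDPSCl with imidazole gives 17.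

2. Step 3. Ionisation of the benzylic C–O bond next to the electron-poor silyloxymethyl carbon may be slow, so that 1,2-hydride shift of the cation (leading to the arylacetaldehyde) or acid cleavage of the silyl ether competes with capture by the weakly nucleophilic sulfinate. The fallback sets out from 4 and returns at 5, forming the C–S bond at the sulfide oxidation level. 4-Methylbenzenethiol with ZnI2 in 1,2-dichloroethane at rt (Lewis-acid thioetherification of a benzylic alcohol by a far better nucleophile) should give 4-bromo-2-[2-(tert-butyldiphenylsilyloxy)-1-(4-methylphenylsulfanyl)ethyl]-6-methoxyphenol F7, and oxidation at sulfur with mCPBA (2.2 equiv, CH2Cl2, 0 °C) gives sulfone 5.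

3. Step 13. Oxidative addition into the electron-rich C5–Br bond may be slow, with catalyst decomposition, and the electron-rich styrene may be arylated at its internal carbon to give the 1,1-diarylethene. The fallback sets out from 20 and returns at 21, fixing regiochemistry and alkene geometry before the coupling. Cross-metathesis of 20 with vinylboronic acid pinacol ester (second-generation Hoveyda–Grubbs catalyst, CH2Cl2, 40 °C) should give 2-{(E)-2-[3,5-bis(tert-butyldimethylsilyloxy)phenyl]ethenyl}-4,4,5,5-tetramethyl-1,3,2-dioxaborolane F8, and Suzuki–Miyaura coupling with 17 (Pd(OAc)2, SPhos, K3PO4, toluene/H2O, 60 °C) gives 21. Any aryl silyl ether lost to the aqueous base converges on 22 in step 14.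

**Further compounds**

F1 | step 10 | 4-bromo-2-iodo-6-methoxyphenol | COc1cc(Br)cc(I)c1O
F2 | step 10 | 5-bromo-1-iodo-3-methoxy-2-{[3-methoxy-4-(triisopropylsilyloxy)phenyl]methoxy}benzene | COc1cc(Br)cc(I)c1OCc1ccc(O[Si](C(C)C)(C(C)C)C(C)C)c(OC)c1
F3 | step 10 | methyl 2-(5-bromo-3-methoxy-2-{[3-methoxy-4-(triisopropylsilyloxy)phenyl]methoxy}phenyl)-2-diazoacetate | COC(=O)C(=[N+]=[N-])c1cc(Br)cc(OC)c1OCc1ccc(O[Si](C(C)C)(C(C)C)C(C)C)c(OC)c1
F4 | step 10 | methyl cis-(2R,3S)-5-bromo-7-methoxy-2-[3-methoxy-4-(triisopropylsilyloxy)phenyl]-2,3-dihydro-1-benzofuran-3-carboxylate | COc1cc([C@@H]2Oc3c(OC)cc(Br)cc3[C@@H]2C(=O)OC)ccc1O[Si](C(C)C)(C(C)C)C(C)C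
F5 | step 10 | methyl trans-(2R,3R)-5-bromo-7-methoxy-2-[3-methoxy-4-(triisopropylsilyloxy)phenyl]-2,3-dihydro-1-benzofuran-3-carboxylate | COc1cc([C@@H]2Oc3c(OC)cc(Br)cc3[C@H]2C(=O)OC)ccc1O[Si](C(C)C)(C(C)C)C(C)C
F6 | step 10 | [(2R,3S)-5-bromo-7-methoxy-2-[3-methoxy-4-(triisopropylsilyloxy)phenyl]-2,3-dihydro-1-benzofuran-3-yl]methanol | COc1cc([C@@H]2Oc3c(OC)cc(Br)cc3[C@H]2CO)ccc1O[Si](C(C)C)(C(C)C)C(C)C
F7 | step 3 | 4-bromo-2-[2-(tert-butyldiphenylsilyloxy)-1-(4-methylphenylsulfanyl)ethyl]-6-methoxyphenol (racemic) | COc1cc(Br)cc(C(CO[Si](c2ccccc2)(c2ccccc2)C(C)(C)C)Sc2ccc(C)cc2)c1O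
F8 | step 13 | 2-{(E)-2-[3,5-bis(tert-butyldimethylsilyloxy)phenyl]ethenyl}-4,4,5,5-tetramethyl-1,3,2-dioxaborolane | CC1(C)OB(/C=C/c2cc(O[Si](C)(C)C(C)(C)C)cc(O[Si](C)(C)C(C)(C)C)c2)OC1(C)C
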